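## Retrosynthetic overview

1. Target 19 ⇐ hydrogenolysis of the ring C benzyl ether and the ring A diphenylmethylene ketal ⇐ (S)-carbinol 18 ⇐ Noyori transfer hydrogenation of macrocyclic aryl ketone 17.
2. 17 ⇐ one bond, ring A oxygen to C-4 of ring B, closed by a fluoride-triggered desilylation/SNAr macro-etherification of the open-chain 4-fluorophenyl benzyl ketone 15. This 18-membered ring is the only ring of the target that has to be built; the four benzene rings are bought.
3. Enabling feature: the carbinol carbon sits on ring B para to the ring B carbon that carries the ring A oxygen. Held at the ketone level it is a para-acyl group that stabilises the Meisenheimer anion at that carbon; afterwards it becomes the only stereocentre.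
4. 15 ⇐ B-alkyl Suzuki–Miyaura coupling (CH2–CH2 bridge; ring A styrene 4 + ring D iodide 13) ⇐ deoxybenzoin by amino-phosphonate olefination/hydrolysis of aldehyde 8 ⇐ ring C–O–ring D ether by SNAr on an ortho-fluorobenzaldehyde.
5. Ring order: temporary dioxole on ring A (step 1), macrocycle (step 9), dioxole opened again in step 11.

Key step: step 9

Assumption: compounds 1, 5, 7 and 9 and all reagents are purchased; the carbinol carbon of the target is (S) (CIP order OH > ring B carbon > CH2 > H), and the 18-membered ring is taken to have no stable atropisomers.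

## Route

Step 1
Reactants: 1 3,4,5-trihydroxybenzaldehyde
Product: 2 7-hydroxy-2,2-diphenyl-1,3-benzodioxole-5-carbaldehyde
Conditions: Ph2CCl2, Ph2O, 175 °C
Reagents that add atoms: dichlorodiphenylmethane, ClC(Cl)(c1ccccc1)c1ccccc1
Why: Ketalisation of a catechol with a gem-dichloride (double O-alkylation with loss of two HCl); the three hydroxyls of 1 are symmetric, so bridging either adjacent pair gives the same dioxole and leaves one free phenol meta to the formyl group.

Step 2
Reactants: 2 7-hydroxy-2,2-diphenyl-1,3-benzodioxole-5-carbaldehyde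
Product: 3 2,2-diphenyl-7-[(triisopropylsilyl)oxy]-1,3-benzodioxole-5-carbaldehyde
Conditions: TIPSCl, imidazole, DMF, rt
Reagents that add atoms: triisopropylsilyl chloride, CC(C)[Si](Cl)(C(C)C)C(C)C
Why: Imidazole-promoted silyl ether formation masks the future nucleophilic phenol as a fluoride-labile group that should survive ylide, borane and palladium chemistry.

Step 3
Reactants: 3 2,2-diphenyl-7-[(triisopropylsilyl)oxy]-1,3-benzodioxole-5-carbaldehyde
Product: 4 5-ethenyl-2,2-diphenyl-7-[(triisopropylsilyl)oxy]-1,3-benzodioxole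
Conditions: Ph3PCH3Br, KOtBu, THF, 0 °C to rt
Reagents that add atoms: methyltriphenylphosphonium bromide, C[P+](c1ccccc1)(c1ccccc1)c1ccccc1.[Br-]
Why: Wittig methylenation of the aryl aldehyde gives the styrene needed for hydroboration, and the non-stabilised ylide does not attack the silyl ether or the ketal.

Step 4
Reactants: 5 2-fluoro-3-hydroxybenzaldehyde
Product: 6 3-(benzyloxy)-2-fluorobenzaldehyde
Conditions: BnBr, K2CO3, DMF, rt
Reagents that add atoms: benzyl bromide, BrCc1ccccc1
Why: Williamson ether synthesis (SN2 at benzyl bromide) on the phenoxide, which at room temperature is far faster than self-condensation by SNAr at the ortho fluorine.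

Step 5
Reactants: 6 3-(benzyloxy)-2-fluorobenzaldehyde; 7 3-iodophenol
Product: 8 3-(benzyloxy)-2-(3-iodophenoxy)benzaldehyde
Conditions: K2CO3, DMF, 110 °C
Reagents that add atoms: none
Why: SNAr in which the phenoxide of 7 adds to C-2 of 6, the Meisenheimer anion is stabilised by the ortho formyl group and fluoride leaves, while the C–I bond is inert in the absence of a metal catalyst.

Step 6
Reactants: 9 4-fluorobenzaldehyde
Product: 11 diphenyl [(4-fluorophenyl)(phenylamino)methyl]phosphonate, via imine 10 (not isolated)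
Conditions: PhNH2, (PhO)2P(O)H, i-PrOH, rt
Reagents that add atoms: aniline, Nc1ccccc1; diphenyl phosphite, O=[PH](Oc1ccccc1)Oc1ccccc1
Why: Kabachnik–Fields reaction, in which condensation to imine 10 and Pudovik addition of the P–H bond give the α-anilino phosphonate as an acyl-anion equivalent of 9 (racemic; its stereocentre is destroyed in step 7).

Step 7
Reactants: 8 3-(benzyloxy)-2-(3-iodophenoxy)benzaldehyde; 11 diphenyl [(4-fluorophenyl)(phenylamino)methyl]phosphonate
Product: 13 2-[3-(benzyloxy)-2-(3-iodophenoxy)phenyl]-1-(4-fluorophenyl)ethan-1-one, via enamine 12 (not isolated)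
Conditions: Cs2CO3, THF/i-PrOH (4:1), rt; then 1 M aq. HCl, rt
Reagents that add atoms: water, O
Why: Horner–Wadsworth–Emmons-type olefination of the phosphonate carbanion with aldehyde 8 gives enamine 12, and acid hydrolysis through its imine tautomer places the carbonyl on the carbon that came from 9 and a CH2 on the former aldehyde carbon, under conditions that spare the aryl iodide and the benzyl ether.

Step 8
Reactants: 4 5-ethenyl-2,2-diphenyl-7-[(triisopropylsilyl)oxy]-1,3-benzodioxole; 13 2-[3-(benzyloxy)-2-(3-iodophenoxy)phenyl]-1-(4-fluorophenyl)ethan-1-one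
Product: 15 open-chain fluoro ketone 2-{3-(benzyloxy)-2-[3-(2-{2,2-diphenyl-7-[(triisopropylsilyl)oxy]-1,3-benzodioxol-5-yl}ethyl)phenoxy]phenyl}-1-(4-fluorophenyl)ethan-1-one, via alkylborane 14 (not isolated)
Conditions: 4, 9-BBN, THF, rt; then 13, PdCl2(dppf) (5 mol %), K3PO4, DMF/H2O, rt to 50 °C
Reagents that add atoms: none
Why: Anti-Markovnikov hydroboration of the styrene with 9-BBN followed by B-alkyl Suzuki–Miyaura coupling (oxidative addition of the C–I bond to zerovalent palladium, base-assisted alkyl transfer from boron, reductive elimination) builds the CH2–CH2 bridge directly with no stilbene to hydrogenate, and the C–F bond, ketone, benzyl ether, ketal and silyl ether should be untouched at this temperature.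

Step 9
Reactants: 15 open-chain fluoro ketone
Product: 17 macrocyclic ketone, via cesium phenoxide 16 (not isolated)
Conditions: CsF (5 equiv), degassed DMF, 100 °C, slow addition of 15 to a final 0.002 M
Reagents that add atoms: none
Why: Fluoride cleaves the aryl O–Si bond of 15 and releases cesium phenoxide 16, whose oxygen adds to C-4 of ring B to give a Meisenheimer anion that is delocalised into the para ketone and then expels fluoride (addition–elimination SNAr), so that fluoride is returned and the silyl fluoride is the only co-product. The closest known reaction types are the SNAr macro-etherification of phenols onto activated fluoroarenes and the fluoride-mediated coupling of aryl silyl ethers with 4-fluorophenyl ketones used for aryl ether ketones. The one ring closed is the 18-membered macrocycle, by intramolecular ipso attack of the ring A oxygen on the C–F carbon of ring B, which joins the two ends of the open chain. No stereocentre is formed; the trigonal ketone carbon that activates the step is converted into the only stereocentre in step 10 under catalyst control. The step needs cyclisation to win over chain growth and oxygen attack at a single carbon: slow addition to about 0.002 M and the gradual, fluoride-limited release of the phenoxide favour the intramolecular path, only one oxygen is unmasked (ring C phenol benzylated, ring A catechol locked in the dioxole), only one carbon bears fluorine, and deprotonation of the CH2 next to the ketone is reversible and switches off its own ring instead of consuming it.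

Step 10
Reactants: 17 macrocyclic ketone
Product: 18 protected (S)-carbinol macrocycle
Conditions: RuCl[(S,S)-TsDPEN](p-cymene) (5 mol %), HCO2H/Et3N (5:2), DMF, 40 °C
Reagents that add atoms: none
Why: Noyori asymmetric transfer hydrogenation, in which the Ru–H/N–H unit of the (S,S)-catalyst transfers hydride and proton through a six-membered transition state to the Re face of the aryl ketone, the face being fixed by the CH/π contact between the p-cymene ligand and ring B, which should give the (S)-carbinol (OH > ring B carbon > CH2 > H) without touching the benzyl ether or the ketal.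

Step 11
Reactants: 18 protected (S)-carbinol macrocycle
Product: 19 target CNP0356934.1
Conditions: H2 (1 atm), 10% Pd/C, EtOAc/MeOH, rt
Reagents that add atoms: none
Why: Catalytic hydrogenolysis of the benzylic C–O bonds of the benzyl ether and of the diphenylmethylene ketal frees the three phenols under neutral conditions at room temperature, under which the non-activated secondary benzylic alcohol and its (S)-configuration should be retained.

## Compound list

1 | 3,4,5-trihydroxybenzaldehyde | O=Cc1cc(O)c(O)c(O)c1 | starting material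
2 | 7-hydroxy-2,2-diphenyl-1,3-benzodioxole-5-carbaldehyde | O=Cc1cc(O)c2OC(c3ccccc3)(c3ccccc3)Oc2c1 | intermediate
3 | 2,2-diphenyl-7-[(triisopropylsilyl)oxy]-1,3-benzodioxole-5-carbaldehyde | O=Cc1cc(O[Si](C(C)C)(C(C)C)C(C)C)c2OC(c3ccccc3)(c3ccccc3)Oc2c1 | intermediate
4 | 5-ethenyl-2,2-diphenyl-7-[(triisopropylsilyl)oxy]-1,3-benzodioxole | C=Cc1cc(O[Si](C(C)C)(C(C)C)C(C)C)c2OC(c3ccccc3)(c3ccccc3)Oc2c1 | intermediate
5 | 2-fluoro-3-hydroxybenzaldehyde | O=Cc1cccc(O)c1F | starting material
6 | 3-(benzyloxy)-2-fluorobenzaldehyde | O=Cc1cccc(OCc2ccccc2)c1F | intermediate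
7 | 3-iodophenol | Oc1cccc(I)c1 | starting material
8 | 3-(benzyloxy)-2-(3-iodophenoxy)benzaldehyde | O=Cc1cccc(OCc2ccccc2)c1Oc1cccc(I)c1 | intermediate
9 | 4-fluorobenzaldehyde | O=Cc1ccc(F)cc1 | starting material
10 | (E)-N-(4-fluorobenzylidene)aniline | Fc1ccc(/C=N/c2ccccc2)cc1 | intermediate (not isolated)
11 | diphenyl [(4-fluorophenyl)(phenylamino)methyl]phosphonate (racemic) | O=P(Oc1ccccc1)(Oc1ccccc1)C(Nc1ccccc1)c1ccc(F)cc1 | intermediate
12 | N-{2-[3-(benzyloxy)-2-(3-iodophenoxy)phenyl]-1-(4-fluorophenyl)ethenyl}aniline (enamine, E/Z mixture) | Fc1ccc(cc1)C(Nc1ccccc1)=Cc1cccc(OCc2ccccc2)c1Oc1cccc(I)c1 | intermediate (not isolated)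
13 | 2-[3-(benzyloxy)-2-(3-iodophenoxy)phenyl]-1-(4-fluorophenyl)ethan-1-one | O=C(Cc1cccc(OCc2ccccc2)c1Oc1cccc(I)c1)c1ccc(F)cc1 | intermediate
14 | 9-{2-[2,2-diphenyl-7-(triisopropylsilyloxy)-1,3-benzodioxol-5-yl]ethyl}-9-borabicyclo[3.3.1]nonane | CC(C)[Si](Oc1cc(CCB2C3CCCC2CCC3)cc2OC(c3ccccc3)(c3ccccc3)Oc12)(C(C)C)C(C)C | intermediate (not isolated)
15 | 2-{3-(benzyloxy)-2-[3-(2-{2,2-diphenyl-7-[(triisopropylsilyl)oxy]-1,3-benzodioxol-5-yl}ethyl)phenoxy]phenyl}-1-(4-fluorophenyl)ethan-1-one | O=C(Cc1cccc(OCc2ccccc2)c1Oc1cccc(CCc2cc(O[Si](C(C)C)(C(C)C)C(C)C)c3OC(c4ccccc4)(c4ccccc4)Oc3c2)c1)c1ccc(F)cc1 | intermediate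
16 | cesium phenoxide of desilylated 15 (olate at C-7 of the benzodioxole) | [Cs+].[O-]c1cc(CCc2cccc(Oc3c(CC(=O)c4ccc(F)cc4)cccc3OCc3ccccc3)c2)cc2OC(c3ccccc3)(c3ccccc3)Oc12 | intermediate (not isolated)
17 | macrocyclic ketone: 18-membered ring; O on C-7 of the 2,2-diphenyl-1,3-benzodioxole (ring A) bonded to C-4 of ring B; ring B C-1–C(=O)–CH2–C-1 of ring C; ring C C-2–O–C-1 of ring D; ring D C-3–CH2CH2–C-5 of the benzodioxole; OBn on C-3 of ring C | O=C1Cc2cccc(OCc3ccccc3)c2Oc2cccc(c2)CCc2cc(Oc3ccc1cc3)c1OC(c3ccccc3)(c3ccccc3)Oc1c2 | intermediate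
18 | protected (S)-carbinol macrocycle: 17 with (S)-CH(OH) in place of C=O | O1c2cc3cc(c2OC1(c4ccccc4)c4ccccc4)Oc1ccc(cc1)[C@@H](O)Cc1cccc(OCc2ccccc2)c1Oc1cccc(c1)CC3 | intermediate
19 | CNP0356934.1: 18 with free catechol on ring A and free phenol on ring C, (S)-carbinol | Oc1cc2cc(c1O)Oc1ccc(cc1)[C@@H](O)Cc1cccc(O)c1Oc1cccc(c1)CC2 | target

## Step count and risks

Total steps: 11. Longest linear sequence: 7 steps (steps 4, 5, 7, 8, 9, 10, 11 from 5; equally steps 1, 2, 3, 8, 9, 10, 11 from 1).

Three steps most likely to fail: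

**Step 9.** The phenoxide may add to the fluoroarene of a second molecule faster than to its own, which would lead to chain growth. Deprotonation of the CH2 next to the ketone may also switch off ring B or start aldol-type condensation. The fallback closes the same O–C bond by copper-catalysed Ullmann etherification at the carbinol oxidation level, where there is no acidic CH2 and no SNAr activation is needed. It sets out from aldehyde 8. 4-Bromobenzaldehyde, aniline and diphenyl phosphite should give, through (E)-N-(4-bromobenzylidene)aniline F1, diphenyl [(4-bromophenyl)(phenylamino)methyl]phosphonate F2. Its Cs2CO3-mediated olefination with 8 should give the enamine N-{2-[3-(benzyloxy)-2-(3-iodophenoxy)phenyl]-1-(4-bromophenyl)ethenyl}aniline F3, which aqueous HCl hydrolyses to 2-[3-(benzyloxy)-2-(3-iodophenoxy)phenyl]-1-(4-bromophenyl)ethan-1-one F4. Transfer hydrogenation of this open-chain aryl benzyl ketone with RuCl[(S,S)-TsDPEN](p-cymene) and HCO2H/Et3N should give (1S)-2-[3-(benzyloxy)-2-(3-iodophenoxy)phenyl]-1-(4-bromophenyl)ethan-1-ol F5. The aryl iodide is then coupled with alkylborane 14 (PdCl2(dppf), K3PO4, rt), selectively because the bromide is now unactivated, to give (1S)-2-{3-(benzyloxy)-2-[3-(2-{2,2-diphenyl-7-[(triisopropylsilyl)oxy]-1,3-benzodioxol-5-yl}ethyl)phenoxy]phenyl}-1-(4-bromophenyl)ethan-1-ol F6. TBAF/AcOH in THF should free the phenol (1S)-2-(3-(benzyloxy)-2-{3-[2-(7-hydroxy-2,2-diphenyl-1,3-benzodioxol-5-yl)ethyl]phenoxy}phenyl)-1-(4-bromophenyl)ethan-1-ol F7. CuI, N,N-dimethylglycine and Cs2CO3 in dioxane at 90 °C under high dilution should then close the ring to 18, where the route is rejoined.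

**Step 10.** Facial selectivity may be poor because the macrocycle holds ring B and the CH2 arm in a fixed conformation that can override the usual aryl/alkyl recognition. Hydride transfer to the electron-rich para-aryloxy ketone may also be slow. The fallback is resolution instead of asymmetric catalysis, and it sets out from 17. NaBH4 in THF/MeOH should give the racemic protected carbinol macrocycle F8. Esterification with (S)-2-methoxy-2-phenylacetic acid (CO[C@H](C(=O)O)c1ccccc1), DCC and DMAP gives two diastereomeric esters. The (S)-carbinol (S)-2-methoxy-2-phenylacetate F9 is separated by chromatography or crystallisation from the (R)-carbinol (S)-2-methoxy-2-phenylacetate F10. Methanolysis of F9 (K2CO3, MeOH) returns 18.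

**Step 11.** Over-reduction may occur, by hydrogenolysis of the para-aryloxy-substituted benzylic C–OH bond, or the diphenylmethylene ketal may be cleaved incompletely. The fallback changes the order of events so that no carbinol is exposed to hydrogen, and it sets out from 17. Hydrogenolysis (H2, Pd/C, EtOAc) at the ketone stage should give the macrocyclic triphenol ketone F11. Transfer hydrogenation of F11 with RuCl[(S,S)-TsDPEN](p-cymene) and HCO2H/Et3N as the last operation should give 19 directly.

Further compounds
F1 | step 9 | (E)-N-(4-bromobenzylidene)aniline | Brc1ccc(/C=N/c2ccccc2)cc1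
F2 | step 9 | diphenyl [(4-bromophenyl)(phenylamino)methyl]phosphonate | O=P(Oc1ccccc1)(Oc1ccccc1)C(Nc1ccccc1)c1ccc(Br)cc1
F3 | step 9 | N-{2-[3-(benzyloxy)-2-(3-iodophenoxy)phenyl]-1-(4-bromophenyl)ethenyl}aniline | Brc1ccc(cc1)C(Nc1ccccc1)=Cc1cccc(OCc2ccccc2)c1Oc1cccc(I)c1
F4 | step 9 | 2-[3-(benzyloxy)-2-(3-iodophenoxy)phenyl]-1-(4-bromophenyl)ethan-1-one | O=C(Cc1cccc(OCc2ccccc2)c1Oc1cccc(I)c1)c1ccc(Br)cc1
F5 | step 9 | (1S)-2-[3-(benzyloxy)-2-(3-iodophenoxy)phenyl]-1-(4-bromophenyl)ethan-1-ol | Brc1ccc(cc1)[C@@H](O)Cc1cccc(OCc2ccccc2)c1Oc1cccc(I)c1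
F6 | step 9 | (1S)-2-{3-(benzyloxy)-2-[3-(2-{2,2-diphenyl-7-[(triisopropylsilyl)oxy]-1,3-benzodioxol-5-yl}ethyl)phenoxy]phenyl}-1-(4-bromophenyl)ethan-1-ol | Brc1ccc(cc1)[C@@H](O)Cc1cccc(OCc2ccccc2)c1Oc1cccc(CCc2cc(O[Si](C(C)C)(C(C)C)C(C)C)c3OC(c4ccccc4)(c4ccccc4)Oc3c2)c1
F7 | step 9 | (1S)-2-(3-(benzyloxy)-2-{3-[2-(7-hydroxy-2,2-diphenyl-1,3-benzodioxol-5-yl)ethyl]phenoxy}phenyl)-1-(4-bromophenyl)ethan-1-ol | Brc1ccc(cc1)[C@@H](O)Cc1cccc(OCc2ccccc2)c1Oc1cccc(CCc2cc(O)c3OC(c4ccccc4)(c4ccccc4)Oc3c2)c1
F8 | step 10 | racemic protected carbinol macrocycle (18 and its enantiomer) | O1c2cc3cc(c2OC1(c4ccccc4)c4ccccc4)Oc1ccc(cc1)C(O)Cc1cccc(OCc2ccccc2)c1Oc1cccc(c1)CC3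
F9 | step 10 | (S)-carbinol (S)-2-methoxy-2-phenylacetate of the protected macrocycle | O1c2cc3cc(c2OC1(c4ccccc4)c4ccccc4)Oc1ccc(cc1)[C@@H](OC(=O)[C@@H](OC)c1ccccc1)Cc1cccc(OCc2ccccc2)c1Oc1cccc(c1)CC3
F10 | step 10 | (R)-carbinol (S)-2-methoxy-2-phenylacetate of the protected macrocycle | O1c2cc3cc(c2OC1(c4ccccc4)c4ccccc4)Oc1ccc(cc1)[C@H](OC(=O)[C@@H](OC)c1ccccc1)Cc1cccc(OCc2ccccc2)c1Oc1cccc(c1)CC3
F11 | step 11 | macrocyclic triphenol ketone (19 with C=O in place of CH(OH)) | O=C1Cc2cccc(O)c2Oc2cccc(c2)CCc2cc(Oc3ccc1cc3)c(O)c(O)c2
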